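The C6 side chain of ring A ends in a tertiary carbinol carbon (C3'') three carbons from the ring, and C6 is ortho to O5; C1''–C3'' and O5 therefore map onto a six-membered aryl lactone fused across C5–C6, and both carbinol methyl groups are disconnected from its carbonyl. In one operation methylmagnesium bromide adds twice to that carbonyl, which builds the dimethyl carbinol, breaks the O5–acyl bond and returns the free 5-hydroxyl. The precursor is kaempferol carrying benzyl ethers at O3, O7 and O4' and a saturated three-carbon acyl bridge from O5 to C6; the bridge is laid from an O5 propiolate, which can reach no ring carbon other than C6.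

Key step: step 5

Remark: the target has no stereocentre, so no step has to control configuration. Flavone numbering is used for the core; the chain carbons are C1'' (on C6), C2'' and C3'' (lactone carbonyl, later the carbinol carbon).

Step 1
Reactants: 1 kaempferol; 2 benzyl bromide
Product: 3 3,7,4'-tri-O-benzylkaempferol
Conditions: BnBr (3.3 equiv), K2CO3 (3.5 equiv), DMF, rt
Reagents that add atoms: benzyl bromide, BrCc1ccccc1
Why: Williamson etherification, in which the 7-, 4'- and 3-hydroxyls are alkylated as their potassium phenoxides while the 5-OH, held in a hydrogen bond to the C4 carbonyl, is the least nucleophilic and should stay free when base and bromide are kept near three equivalents.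

Step 2
Reactants: 3 3,7,4'-tri-O-benzylkaempferol; 4 propiolic acid (1.5 equiv)
Product: 6 3,7,4'-tri-O-benzylkaempferol 5-O-propiolate, via O-acylisourea 5 (not isolated)
Conditions: DCC (1.5 equiv), DMAP (0.1 equiv), CH2Cl2, 0 °C → rt
Reagents that add atoms: propiolic acid, C#CC(=O)O
Why: Steglich esterification, in which the carbodiimide converts the acid into O-acylisourea 5 and DMAP passes the acyl group to the only free hydroxyl, the hydrogen-bonded 5-OH, while the low temperature and the absence of a stoichiometric base hold back conjugate addition to the ynoate.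

Step 3
Reactants: 6 3,7,4'-tri-O-benzylkaempferol 5-O-propiolate
Product: 7 3,7,4'-tri-O-benzylkaempferol with a 2-pyranone ring fused across C5–C6 (O5–C(=O)–CH=CH–C6)
Conditions: [(2-biphenylyl)P(t-Bu)2]Au(NCMe)SbF6 (5 mol %), CH2Cl2, rt
Reagents that add atoms: none
Why: Gold-catalysed intramolecular hydroarylation of an aryl propiolate (6-endo-dig, Friedel–Crafts type), in which the cationic monovalent gold complex activates the alkyne, C6 (the only unsubstituted carbon ortho to O5, activated by O7 ortho and O1 para) attacks the terminal alkyne carbon, and protodeauration gives the fused pyranone under neutral conditions that should leave the benzyl ethers untouched.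

Step 4
Reactants: 7 3,7,4'-tri-O-benzylkaempferol with a 2-pyranone ring fused across C5–C6
Product: 8 3,7,4'-tri-O-benzylkaempferol with a saturated lactone ring fused across C5–C6 (O5–C(=O)–CH2–CH2–C6)
Conditions: [(Ph3P)CuH]6 (0.5 equiv), H2O (3 equiv), degassed toluene, rt
Reagents that add atoms: none
Why: Copper hydride conjugate reduction, in which the soft hydride adds to C1'' (β to the lactone carbonyl) and water protonates C2'', while the tetrasubstituted, oxygen-rich C2=C3 bond of the flavone, the aryl ester carbonyl and the benzyl ethers should not react with this reagent.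

Step 5
Reactants: 8 3,7,4'-tri-O-benzylkaempferol with a saturated lactone ring fused across C5–C6; 9 methylmagnesium bromide
Product: 11 3,7,4'-tri-O-benzyl-6-(3-hydroxy-3-methylbutyl)kaempferol, via ketone magnesium phenoxide 10 (not isolated)
Conditions: MeMgBr (3.0 equiv), THF, −78 → 0 °C; then sat. aq. NH4Cl
Reagents that add atoms: methylmagnesium bromide, C[Mg]Br
Why: Double Grignard addition to an aryl lactone, the known conversion of dihydrocoumarins into 2-(3-hydroxy-3-methylbutyl)phenols. The first equivalent adds to the lactone carbonyl C3'', the tetrahedral intermediate expels the O5 phenoxide to give the magnesium phenoxide of methyl ketone 10, and the second equivalent adds to this ketone to give the tertiary alkoxide; aqueous NH4Cl then frees the carbinol and the 5-OH. No ring is closed (the lactone ring is opened) and no stereocentre arises, because C3'' ends up with two identical methyl groups. The selectivity needed is attack at the lactone carbonyl, and then at the ketone, in preference to C4 and C2 of the pyranone. It is secured by the much higher electrophilicity of an aryl ester compared with the C4 carbonyl (a vinylogous ester that also receives electron density from O7 and O3), by the low temperature, and by the magnesium phenoxide released at O5, which chelates the C4 carbonyl as soon as the ring opens.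

Step 6
Reactants: 11 3,7,4'-tri-O-benzyl-6-(3-hydroxy-3-methylbutyl)kaempferol
Product: 12 6-(3-hydroxy-3-methylbutyl)kaempferol
Conditions: H2 (1 atm), 10% Pd/C, THF–MeOH, rt
Reagents that add atoms: none
Why: Catalytic hydrogenolysis of the three benzyl ethers under neutral conditions, which should spare the tertiary alcohol (acid would cyclise it onto O5 or O7 or dehydrate it) and, when the reaction is stopped after three equivalents of hydrogen, the tetrasubstituted C2=C3 bond of the flavonol.

Compound list
1 | kaempferol (3,5,7-trihydroxy-2-(4-hydroxyphenyl)-4H-chromen-4-one) | O=c1c(O)c(-c2ccc(O)cc2)oc2cc(O)cc(O)c12 | starting material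
2 | benzyl bromide | BrCc1ccccc1 | starting material
3 | 3,7,4'-tri-O-benzylkaempferol (3,7-bis(benzyloxy)-2-[4-(benzyloxy)phenyl]-5-hydroxy-4H-chromen-4-one) | O=c1c(OCc2ccccc2)c(-c2ccc(OCc3ccccc3)cc2)oc2cc(OCc3ccccc3)cc(O)c12 | intermediate
4 | propiolic acid (prop-2-ynoic acid) | C#CC(=O)O | starting material
5 | O-propioloyl-N,N'-dicyclohexylisourea (activated acid, not isolated) | C#CC(=O)OC(=NC1CCCCC1)NC1CCCCC1 | intermediate
6 | 3,7,4'-tri-O-benzylkaempferol 5-O-propiolate | C#CC(=O)Oc1cc(OCc2ccccc2)cc2oc(-c3ccc(OCc4ccccc4)cc3)c(OCc3ccccc3)c(=O)c12 | intermediate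
7 | 3,7,4'-tri-O-benzylkaempferol with a 2-pyranone ring fused across C5–C6, O5–C(=O)–CH=CH–C6 (5,9-bis(benzyloxy)-8-[4-(benzyloxy)phenyl]-2H,10H-pyrano[2,3-f]chromene-2,10-dione) | O=c1ccc2c(OCc3ccccc3)cc3oc(-c4ccc(OCc5ccccc5)cc4)c(OCc4ccccc4)c(=O)c3c2o1 | intermediate
8 | 3,7,4'-tri-O-benzylkaempferol with a saturated lactone ring fused across C5–C6, O5–C(=O)–CH2–CH2–C6 (5,9-bis(benzyloxy)-8-[4-(benzyloxy)phenyl]-3,4-dihydro-2H,10H-pyrano[2,3-f]chromene-2,10-dione) | O=C1CCc2c(OCc3ccccc3)cc3oc(-c4ccc(OCc5ccccc5)cc4)c(OCc4ccccc4)c(=O)c3c2O1 | intermediate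
9 | methylmagnesium bromide | C[Mg]Br | starting material
10 | bromomagnesium 5-phenoxide of 3,7,4'-tri-O-benzyl-6-(3-oxobutyl)kaempferol (not isolated) | CC(=O)CCc1c(OCc2ccccc2)cc2oc(-c3ccc(OCc4ccccc4)cc3)c(OCc3ccccc3)c(=O)c2c1O[Mg]Br | intermediate
11 | 3,7,4'-tri-O-benzyl-6-(3-hydroxy-3-methylbutyl)kaempferol | CC(C)(O)CCc1c(OCc2ccccc2)cc2oc(-c3ccc(OCc4ccccc4)cc3)c(OCc3ccccc3)c(=O)c2c1O | intermediate
12 | 6-(3-hydroxy-3-methylbutyl)kaempferol (3,5,7-trihydroxy-6-(3-hydroxy-3-methylbutyl)-2-(4-hydroxyphenyl)-4H-chromen-4-one) | CC(C)(O)CCc1c(O)cc2oc(-c3ccc(O)cc3)c(O)c(=O)c2c1O | target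

Total step count: 6
Longest linear sequence: 6 steps (1 → 12)

Steps most likely to fail

1. Step 5 (key step). The Grignard reagent may add to the pyranone (C4 or C2) before the phenoxide is set free, or it may deprotonate the ketone stage so that the second methyl group is not delivered. The fallback sets out from lactone 8 and separates the two carbon–carbon bond formations. Me(MeO)NH·HCl and AlMe3 in CH2Cl2 should open the lactone to N-methoxy-N-methyl-3-(3,7,4'-tri-O-benzylkaempferol-6-yl)propanamide F1, which has a free 5-OH. The first equivalent of MeMgBr turns that hydroxyl into the chelating magnesium phenoxide, and a second equivalent adds once to the amide to give, after work-up, 3,7,4'-tri-O-benzyl-6-(3-oxobutyl)kaempferol F2. The weakly basic methylcerium reagent from MeLi and CeCl3 (THF, −78 °C, in excess to allow for the phenol) should then add to the ketone, and the sequence comes back to the route at 11.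

2. Step 2. Acylation of the hydrogen-bonded 5-OH may be so slow that the activated ynoate is lost by rearrangement to the N-acylurea and by conjugate addition of DMAP or phenoxide. The fallback sets out from 3 and replaces the O5 tether by a halogen at C6. BnMe3N ICl2 with CaCO3 in CH2Cl2–MeOH iodinates ortho to the free 5-OH and should give 6-iodo-3,7,4'-tri-O-benzylkaempferol F3. Negishi coupling with (3-ethoxy-3-oxopropyl)zinc bromide (Pd(OAc)2, SPhos, THF, excess zinc reagent to allow for the phenol) should give ethyl 3-(3,7,4'-tri-O-benzylkaempferol-6-yl)propanoate F4. p-TsOH in refluxing toluene with removal of ethanol then closes the lactone, and the sequence comes back to the route at 8.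

3. Step 3. Attack of C6 on the activated alkyne may be too slow, because the acylated O5 and the pyranone lower the nucleophilicity of ring A, so that alkyne hydration or binding of the catalyst to the C4 carbonyl takes over. The fallback sets out from 3 and delivers the carbon to C6 by a sigmatropic shift instead of an electrophilic ring closure. Allyl bromide and K2CO3 in DMF at 60 °C should give 5-O-allyl-3,7,4'-tri-O-benzylkaempferol F5. Aromatic Claisen rearrangement in N,N-diethylaniline at about 190 °C moves the allyl group to C6, the only free ortho position, to give 6-allyl-3,7,4'-tri-O-benzylkaempferol F6. Hydroboration with 9-BBN (in excess, since the phenol consumes some) and oxidation with NaBO3 should give 3,7,4'-tri-O-benzyl-6-(3-hydroxypropyl)kaempferol F7. Catalytic (n-Pr)4N RuO4 with N-methylmorpholine N-oxide (4 Å sieves, CH2Cl2) oxidises the primary alcohol to the aldehyde, which closes to the lactol with the 5-OH and is oxidised further to the lactone, and the sequence comes back to the route at 8.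

Further compounds
F1 | step 5 | N-methoxy-N-methyl-3-(3,7,4'-tri-O-benzylkaempferol-6-yl)propanamide | CON(C)C(=O)CCc1c(OCc2ccccc2)cc2oc(-c3ccc(OCc4ccccc4)cc3)c(OCc3ccccc3)c(=O)c2c1O
F2 | step 5 | 3,7,4'-tri-O-benzyl-6-(3-oxobutyl)kaempferol | CC(=O)CCc1c(OCc2ccccc2)cc2oc(-c3ccc(OCc4ccccc4)cc3)c(OCc3ccccc3)c(=O)c2c1O
F3 | step 2 | 6-iodo-3,7,4'-tri-O-benzylkaempferol | O=c1c(OCc2ccccc2)c(-c2ccc(OCc3ccccc3)cc2)oc2cc(OCc3ccccc3)c(I)c(O)c12
F4 | step 2 | ethyl 3-(3,7,4'-tri-O-benzylkaempferol-6-yl)propanoate | CCOC(=O)CCc1c(OCc2ccccc2)cc2oc(-c3ccc(OCc4ccccc4)cc3)c(OCc3ccccc3)c(=O)c2c1O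
F5 | step 3 | 5-O-allyl-3,7,4'-tri-O-benzylkaempferol | C=CCOc1cc(OCc2ccccc2)cc2oc(-c3ccc(OCc4ccccc4)cc3)c(OCc3ccccc3)c(=O)c12
F6 | step 3 | 6-allyl-3,7,4'-tri-O-benzylkaempferol | C=CCc1c(OCc2ccccc2)cc2oc(-c3ccc(OCc4ccccc4)cc3)c(OCc3ccccc3)c(=O)c2c1O
F7 | step 3 | 3,7,4'-tri-O-benzyl-6-(3-hydroxypropyl)kaempferol | OCCCc1c(OCc2ccccc2)cc2oc(-c3ccc(OCc4ccccc4)cc3)c(OCc3ccccc3)c(=O)c2c1O
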